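A small charge of free catalyst makes some target and then the readings stand level: from 30.0 min on, the mean target is 13.0% in alder, 24.5% in maple and 45.4% in oak, which is less than the substrate share of the oak charge, 90.9%.

| flask | substrate | other conformer | free catalyst | remark | time |
|---|---|---|---|---|---|
| alder | 1 M | 0.10 M | 0.65 mM | run made earlier |  |
| oak | 1 M | 0.10 M | 2.6 mM | run made earlier |  |
| maple | 1 M | 0.15 M | 1.3 mM | run made earlier |  |
| flask | 1.0 M | 0.100 M | 1.3 mM |  | 1.5 h |

- alder (time / min: isomer of the product / %, target / %): 4.00: 10, 5; 12.0: 10, 13; 20.0: 12, 9; 30.0: 12, 13; 40.0: 12, 13; 60.0: 16, 12; 80.0: 15, 14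
- oak (time / min: isomer of the product / %, target / %): 10.0: 11, 33; 20.0: 11, 40; 30.0: 10, 45; 40.0: 12, 45; 50.0: 12, 49; 60.0: 16, 44; 80.0: 13, 44
- maple (time / min: isomer of the product / %, target / %): 6.00: 16, 13; 10.0: 15, 20; 20.0: 14, 22; 40.0: 15, 25; 80.0: 20, 24

(scatter of a reading: 1.5 percentage points)

- steps under discussion: free catalyst + other conformer -> free catalyst + isomer of the product; substrate <-> dormant form; substrate + free catalyst -> free catalyst + target; free catalyst -> spent catalyst; substrate <-> other conformer

* share of isomer of the product in isomer of the product plus target at 1.5 s
* share of isomer of the product in isomer of the product plus target at 80 s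
* share of isomer of the product in isomer of the product plus target at 1.5 h

From alder to oak the catalyst grows by a factor 4.00 and the target by 3.49, so I work with the fraction left. If substrate loss is pseudo-first-order at each moment and the catalyst decays on its own clock, ln(1/fraction left) is proportional to c(free catalyst) charged. With the substrate share of the maple charge at 87.0%, that slope is the lifetime dose per unit of catalyst 0.253 mM⁻¹, the mean of these run values:

alder 0.237 mM⁻¹, maple 0.255 mM⁻¹, oak 0.266 mM⁻¹

For the flask:

fraction left = 0.720

target = 25.5%

Alder and oak share the flask's other-conformer charge, and their isomer readings at 60.0 min and 80.0 min average 15.0%. So my share at 1.5 h is 37.1%.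

The weak link is the share at 1.5 s. I take the ratio of the starting rates, in which the catalyst cancels; it serves while little other conformer has been used. The first maple target reading, with catalyst decay set aside, gives k(target) near 0.0208 mM⁻¹ min⁻¹. The first alder isomer reading, taken 3 percentage points low, gives k(isomer) of at least 0.565 mM⁻¹ min⁻¹. With these two values my share is an estimate, not a bound:

share ≈ 73.1%

The forecast says 92%, 66% and 38%, against my 37.1% for the last, and calls the first “probably above 90%, though poorly bounded”.

The flask gives 98.2%, 67.8% and 38.1%.

    free catalyst + other conformer → free catalyst + isomer of the product (k = 25000 M⁻¹ min⁻¹)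
    substrate ⇌ dormant form (K = 0.420, k = 0.0680 min⁻¹)
    substrate + free catalyst → free catalyst + target (k = 32.0 M⁻¹ min⁻¹)
    free catalyst → spent catalyst (k = 0.0910 min⁻¹)
    substrate ⇌ other conformer (K = 0.0730, k = 0.00250 min⁻¹)

The two part at 1.5 s, by 6.2 points. At 1.50 h the flask holds 26.7% target against my 25.5%. A neighbouring flask charged with 0.0052 M of free catalyst takes the same dose 0.253 mM⁻¹: its fraction left is 0.268, so I reckon 66.5% target. That neighbouring flask gives 66.9% target and 12.8% isomer of the product at 1.50 h, a share of 16.1%.

The runs are simulated on assumed constants; noise was put on by code.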